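The tetrahydrofuran ring is disconnected at the O1–C2 ether bond. C2 is the benzylic carbon of the electron-rich 3,4,5-trimethoxyphenyl ring, and the hydroxyl oxygen on C5 can reach it through a five-membered transition state, so a benzylic C–H bond can be converted directly into the ring ether. Anodic oxidation of an acyclic (S)-configured 2-methylene-butan-1-ol, carrying a silyloxymethyl arm at C3 and the trimethoxybenzyl group, closes the ring, forms O1–C2 and sets C2 trans to C3 in one operation. The C4 exocyclic methylene that remains then receives the 3,4-dimethoxyphenyl group by hydroboration and B-alkyl Suzuki coupling, which sets C4.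

Key step: step 8

Remark on numbering and configuration: ring atoms are O1, C2 (aryl), C3 (CH2O arm), C4 (benzyl), C5; the target SMILES is read as (2R,3S,4S), that is 2,3-trans and 3,4-cis.
Remark on design: the C3 arm is carried as a triisopropylsilyl ether, and the single stereocentre of the precursor is set by an auxiliary-controlled enolate alkylation.

Step 1
Reactants: 1 (S)-4-benzyl-1,3-oxazolidin-2-one; 2 pent-4-enoyl chloride
Product: 3 (S)-4-benzyl-3-(pent-4-enoyl)-1,3-oxazolidin-2-one
Conditions: n-BuLi, THF, −78 °C; then 2, −78 → 0 °C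
Reagents that add atoms: none
Why: N-acylation of the lithiated oxazolidinone with the acid chloride is the standard entry to an Evans imide and leaves the auxiliary stereocentre and the terminal alkene untouched.

Step 2
Reactants: 3 (S)-4-benzyl-3-(pent-4-enoyl)-1,3-oxazolidin-2-one; 4 3,4,5-trimethoxybenzyl bromide
Product: 5 (S)-4-benzyl-3-[(2R)-2-(3,4,5-trimethoxybenzyl)pent-4-enoyl]-1,3-oxazolidin-2-one
Conditions: NaN(SiMe3)2, THF, −78 °C; then 4, −78 → −40 °C
Reagents that add atoms: none
Why: Evans asymmetric alkylation, in which the chelated Z sodium enolate is benzylated by the reactive benzylic bromide on the face opposite the benzyl group of the auxiliary, so that the future C3 centre is set as (2R) in 5 and any minor diastereomer can be removed by chromatography.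

Step 3
Reactants: 5 (S)-4-benzyl-3-[(2R)-2-(3,4,5-trimethoxybenzyl)pent-4-enoyl]-1,3-oxazolidin-2-one
Product: 6 (R)-2-(3,4,5-trimethoxybenzyl)pent-4-en-1-ol
Conditions: NaBH4, THF/H2O (3:1), 0 °C → rt
Reagents that add atoms: none
Why: Reductive cleavage of the N-acyl oxazolidinone by borohydride attacks the exocyclic imide carbonyl, frees auxiliary 1 for reuse and gives the primary alcohol without enolising the α-stereocentre or touching the alkene.

Step 4
Reactants: 6 (R)-2-(3,4,5-trimethoxybenzyl)pent-4-en-1-ol
Product: 7 (R)-triisopropyl{[2-(3,4,5-trimethoxybenzyl)pent-4-en-1-yl]oxy}silane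
Conditions: TIPSCl, imidazole, DMF, rt
Reagents that add atoms: triisopropylsilyl chloride, CC(C)[Si](Cl)(C(C)C)C(C)C
Why: Silylation of an unhindered primary alcohol, the triisopropylsilyl ether being chosen because it should withstand the protic anodic medium of step 8 and the aqueous base of step 9 and adds bulk next to C3.

Step 5
Reactants: 7 (R)-triisopropyl{[2-(3,4,5-trimethoxybenzyl)pent-4-en-1-yl]oxy}silane
Product: 8 (S)-4-(3,4,5-trimethoxyphenyl)-3-{[(triisopropylsilyl)oxy]methyl}butanal
Conditions: K2OsO4·2H2O (cat.), NaIO4, 2,6-lutidine, dioxane/H2O (3:1), rt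
Reagents that add atoms: sodium periodate, [Na+].[O-]I(=O)(=O)=O
Why: Lemieux–Johnson oxidative cleavage of the terminal alkene (osmium-catalysed dihydroxylation, then periodate glycol cleavage) gives the aldehyde under buffered, ozone-free conditions that leave the electron-rich arene, the silyl ether and the β-stereocentre untouched, the change of descriptor from R to S being only a change of substituent priorities.

Step 6
Reactants: 8 (S)-4-(3,4,5-trimethoxyphenyl)-3-{[(triisopropylsilyl)oxy]methyl}butanal
Product: 9 (S)-2-methylene-4-(3,4,5-trimethoxyphenyl)-3-{[(triisopropylsilyl)oxy]methyl}butanal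
Conditions: 37% aq. HCHO, pyrrolidine (10 mol%), EtCO2H (10 mol%), i-PrOH, 45 °C
Reagents that add atoms: formaldehyde, C=O
Why: Amine-catalysed α-methylenation of an aldehyde (Mannich condensation through the enamine, then elimination of the amine) needs only the free α-CH2 of 8, while the stereocentre sits β to the carbonyl and is not part of the enamine.

Step 7
Reactants: 9 (S)-2-methylene-4-(3,4,5-trimethoxyphenyl)-3-{[(triisopropylsilyl)oxy]methyl}butanal
Product: 10 (S)-2-methylene-4-(3,4,5-trimethoxyphenyl)-3-{[(triisopropylsilyl)oxy]methyl}butan-1-ol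
Conditions: NaBH4, CeCl3·7H2O, MeOH, −20 → 0 °C
Reagents that add atoms: none
Why: Luche reduction delivers hydride to the carbonyl carbon of the enal only, giving the allylic alcohol and leaving the alkene, the silyl ether and the stereocentre unchanged.

Step 8
Reactants: 10 (S)-2-methylene-4-(3,4,5-trimethoxyphenyl)-3-{[(triisopropylsilyl)oxy]methyl}butan-1-ol
Product: 11 triisopropyl{[(2R,3S)-4-methylene-2-(3,4,5-trimethoxyphenyl)tetrahydrofuran-3-yl]methoxy}silane
Conditions: graphite anode, Pt cathode, undivided cell, constant current, 2.0–2.2 F/mol, Bu4NClO4 (0.1 M), 2,6-lutidine (2 equiv), CH2Cl2/HFIP (4:1), rt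
Reagents that add atoms: none
Why: Only the trimethoxyarene is oxidised at the potential the cell settles at (the 1,1-disubstituted alkene, the hydroxyl group and the silyl ether need far more positive potentials); its radical cation loses the acidified C2 benzylic proton to lutidine, the benzylic radical is oxidised at once, and the C2 cation is trapped by the hydroxyl oxygen on C5 while hydrogen is evolved at the cathode. The closest known reaction type is anodic (or quinone-mediated) benzylic C–H oxidation of electron-rich alkylarenes with capture of the cation by a tethered alcohol to give cyclic benzylic ethers, applied here to a new substrate. The tetrahydrofuran ring closes in the 5-exo-trig mode, the oxygen adding to the trigonal C2 whose cationic π system (C2–aryl) stays outside the new ring. The new C2 stereocentre is controlled by the C3 stereocentre: the aryl group takes the face trans to the bulky silyloxymethyl arm in the envelope transition state, and since the product ether can re-ionise in the HFIP medium any cis isomer should drain to the more stable trans ether. The step needs site selectivity (a single oxidisable arene and a single benzylic CH2 in 10, because the second aryl group is brought in only in step 9), chemoselectivity against loss of the C3 proton from the cation (the five-ring capture is intramolecular and the medium only weakly basic) and a stop at the ether stage, which the limited charge and the higher oxidation potential of the product ether should secure.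

Step 9
Reactants: 11 triisopropyl{[(2R,3S)-4-methylene-2-(3,4,5-trimethoxyphenyl)tetrahydrofuran-3-yl]methoxy}silane; 12 4-bromo-1,2-dimethoxybenzene
Product: 14 {[(2R,3S,4S)-4-(3,4-dimethoxybenzyl)-2-(3,4,5-trimethoxyphenyl)tetrahydrofuran-3-yl]methoxy}triisopropylsilane, via alkylborane 13 (not isolated)
Conditions: 9-BBN dimer, THF, 0 °C → rt; then 12, Pd(dppf)Cl2·CH2Cl2 (5 mol%), aq. K3PO4, DMF, 60 °C
Reagents that add atoms: none
Why: Hydroboration followed by B-alkyl Suzuki–Miyaura coupling, in which 9-BBN places boron on the exocyclic CH2 and delivers hydrogen to C4 from the ring face anti to the adjacent C3 silyloxymethyl arm, so that the CH2B group and hence the new benzyl group end up cis to that arm (4S), and the primary alkylborane then couples with aryl bromide 12 without touching any stereocentre.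

Step 10
Reactants: 14 {[(2R,3S,4S)-4-(3,4-dimethoxybenzyl)-2-(3,4,5-trimethoxyphenyl)tetrahydrofuran-3-yl]methoxy}triisopropylsilane
Product: 15 [(2R,3S,4S)-4-(3,4-dimethoxybenzyl)-2-(3,4,5-trimethoxyphenyl)tetrahydrofuran-3-yl]methanol
Conditions: Bu4NF, THF, 0 °C → rt
Reagents that add atoms: none
Why: Fluoride-induced cleavage of the silyl ether frees the primary alcohol and cannot affect the three ring stereocentres or the aryl methyl ethers.

Compound list
1 | (S)-4-benzyl-1,3-oxazolidin-2-one | O=C1N[C@@H](Cc2ccccc2)CO1 | starting material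
2 | pent-4-enoyl chloride | C=CCCC(=O)Cl | starting material
3 | (S)-4-benzyl-3-(pent-4-enoyl)-1,3-oxazolidin-2-one | C=CCCC(=O)N1[C@@H](Cc2ccccc2)COC1=O | intermediate
4 | 3,4,5-trimethoxybenzyl bromide | COc1cc(CBr)cc(OC)c1OC | starting material
5 | (S)-4-benzyl-3-[(2R)-2-(3,4,5-trimethoxybenzyl)pent-4-enoyl]-1,3-oxazolidin-2-one | C=CC[C@@H](C(=O)N1[C@@H](Cc2ccccc2)COC1=O)Cc1cc(OC)c(OC)c(OC)c1 | intermediate
6 | (R)-2-(3,4,5-trimethoxybenzyl)pent-4-en-1-ol | C=CC[C@@H](CO)Cc1cc(OC)c(OC)c(OC)c1 | intermediate
7 | (R)-triisopropyl{[2-(3,4,5-trimethoxybenzyl)pent-4-en-1-yl]oxy}silane | C=CC[C@@H](CO[Si](C(C)C)(C(C)C)C(C)C)Cc1cc(OC)c(OC)c(OC)c1 | intermediate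
8 | (S)-4-(3,4,5-trimethoxyphenyl)-3-{[(triisopropylsilyl)oxy]methyl}butanal | O=CC[C@@H](CO[Si](C(C)C)(C(C)C)C(C)C)Cc1cc(OC)c(OC)c(OC)c1 | intermediate
9 | (S)-2-methylene-4-(3,4,5-trimethoxyphenyl)-3-{[(triisopropylsilyl)oxy]methyl}butanal | C=C(C=O)[C@@H](CO[Si](C(C)C)(C(C)C)C(C)C)Cc1cc(OC)c(OC)c(OC)c1 | intermediate
10 | (S)-2-methylene-4-(3,4,5-trimethoxyphenyl)-3-{[(triisopropylsilyl)oxy]methyl}butan-1-ol, precursor of the key step | OCC(=C)[C@@H](CO[Si](C(C)C)(C(C)C)C(C)C)Cc1cc(OC)c(OC)c(OC)c1 | intermediate
11 | triisopropyl{[(2R,3S)-4-methylene-2-(3,4,5-trimethoxyphenyl)tetrahydrofuran-3-yl]methoxy}silane, product of the key step | C=C1CO[C@@H](c2cc(OC)c(OC)c(OC)c2)[C@@H]1CO[Si](C(C)C)(C(C)C)C(C)C | intermediate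
12 | 4-bromo-1,2-dimethoxybenzene | COc1ccc(Br)cc1OC | starting material
13 | 9-{[(3S,4S,5R)-4-{[(triisopropylsilyl)oxy]methyl}-5-(3,4,5-trimethoxyphenyl)tetrahydrofuran-3-yl]methyl}-9-borabicyclo[3.3.1]nonane, the alkylborane, not isolated | B1(C[C@@H]2CO[C@@H](c3cc(OC)c(OC)c(OC)c3)[C@@H]2CO[Si](C(C)C)(C(C)C)C(C)C)C2CCCC1CCC2 | intermediate
14 | {[(2R,3S,4S)-4-(3,4-dimethoxybenzyl)-2-(3,4,5-trimethoxyphenyl)tetrahydrofuran-3-yl]methoxy}triisopropylsilane | COc1ccc(C[C@@H]2CO[C@@H](c3cc(OC)c(OC)c(OC)c3)[C@@H]2CO[Si](C(C)C)(C(C)C)C(C)C)cc1OC | intermediate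
15 | [(2R,3S,4S)-4-(3,4-dimethoxybenzyl)-2-(3,4,5-trimethoxyphenyl)tetrahydrofuran-3-yl]methanol | COc1ccc(C[C@@H]2CO[C@@H](c3cc(OC)c(OC)c(OC)c3)[C@@H]2CO)cc1OC | target

Total step count: 10
Longest linear sequence: 10 steps (1 and 2 to 15)

Steps most likely to fail

1. Step 8. The C2 cation may lose the C3 proton and give a styrene instead of being trapped. The product ether may also be oxidised further at C2, or the arene radical cation may couple with a second molecule. The fallback makes the benzylic C–O bond by an aldol addition and closes the ring by acid-mediated cyclodehydration, all known chemistry; it sets out from 2 and returns to the route at 11.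
   - Acid chloride 2 acylates (R)-4-benzyl-1,3-oxazolidin-2-one (n-BuLi, THF, −78 °C) to give the enantiomeric imide F1. The other auxiliary antipode is needed because aldol and alkylation use opposite enolate faces.
   - Evans syn-aldol reaction (Bu2BOTf, i-Pr2NEt, CH2Cl2, −78 → 0 °C, then 3,4,5-trimethoxybenzaldehyde) should give the syn-aldol adduct F2, which already has the C2 and C3 configurations of 11.
   - NaBH4 in THF/H2O removes the auxiliary and gives the 1,3-diol F3.
   - TIPSCl and imidazole silylate the primary hydroxyl selectively to give the mono-silyl ether F4.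
   - Lemieux–Johnson cleavage (K2OsO4·2H2O, NaIO4, 2,6-lutidine) gives the lactol F5.
   - α-Methylenation (aq. HCHO, pyrrolidine, EtCO2H) gives the methylene lactol F6.
   - Luche reduction (NaBH4, CeCl3·7H2O) opens it to the 1,4-diol F7.
   - Catalytic camphorsulfonic acid in CH2Cl2 ionises the benzylic alcohol, and the C5 hydroxyl closes the ring to the 2,3-trans ether 11.

2. Step 9. The two faces of the exocyclic alkene may be poorly discriminated in the hydroboration, or the β-branched alkylborane may transmetalate slowly and protodeboronate. The fallback forms the C–C bond by metathesis and sets C4 by hydrogenation; it sets out from 11 and returns at 14.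
   - Olefin cross-metathesis of 11 with 3,4-dimethoxystyrene (second-generation Hoveyda–Grubbs catalyst, toluene, 60 °C) should give the 4-(3,4-dimethoxybenzylidene)tetrahydrofuran F8 as an E/Z mixture.
   - Heterogeneous hydrogenation (H2, Pd/C, EtOAc, rt) is expected to add hydrogen from the face anti to the C3 arm and give 14.

3. Step 6. The C3 stereocentre may erode, or the double bond may migrate, through a dienamine of the product enal; the enal may also oligomerise under amine catalysis. The fallback methylenates at the ester oxidation level without iminium catalysis; it sets out from 8 and returns at 10.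
   - Pinnick oxidation (NaClO2, NaH2PO4, 2-methyl-2-butene, t-BuOH/H2O) gives the carboxylic acid F9.
   - Me3SiCHN2 in MeOH/toluene gives the methyl ester F10.
   - The lithium enolate (lithium diisopropylamide, THF, −78 °C) is aminomethylated with dimethylmethyleneiminium iodide to the Mannich base F11.
   - N-Methylation with MeI gives the quaternary ammonium iodide F12, and elimination with DBU gives the α-methylene ester F13.
   - Reduction with i-Bu2AlH (CH2Cl2, −78 °C) gives 10.

Further compounds
F1 | step 8 | (R)-4-benzyl-3-(pent-4-enoyl)-1,3-oxazolidin-2-one | C=CCCC(=O)N1[C@H](Cc2ccccc2)COC1=O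
F2 | step 8 | (R)-4-benzyl-3-{(2R)-2-[(R)-hydroxy(3,4,5-trimethoxyphenyl)methyl]pent-4-enoyl}-1,3-oxazolidin-2-one | C=CC[C@@H](C(=O)N1[C@H](Cc2ccccc2)COC1=O)[C@@H](O)c1cc(OC)c(OC)c(OC)c1
F3 | step 8 | (1R,2S)-2-(hydroxymethyl)-1-(3,4,5-trimethoxyphenyl)pent-4-en-1-ol | C=CC[C@@H](CO)[C@@H](O)c1cc(OC)c(OC)c(OC)c1
F4 | step 8 | (1R,2S)-1-(3,4,5-trimethoxyphenyl)-2-{[(triisopropylsilyl)oxy]methyl}pent-4-en-1-ol | C=CC[C@@H](CO[Si](C(C)C)(C(C)C)C(C)C)[C@@H](O)c1cc(OC)c(OC)c(OC)c1
F5 | step 8 | (4S,5R)-5-(3,4,5-trimethoxyphenyl)-4-{[(triisopropylsilyl)oxy]methyl}tetrahydrofuran-2-ol, anomeric mixture | OC1C[C@@H](CO[Si](C(C)C)(C(C)C)C(C)C)[C@H](c2cc(OC)c(OC)c(OC)c2)O1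
F6 | step 8 | (4S,5R)-3-methylene-5-(3,4,5-trimethoxyphenyl)-4-{[(triisopropylsilyl)oxy]methyl}tetrahydrofuran-2-ol, anomeric mixture | OC1O[C@@H](c2cc(OC)c(OC)c(OC)c2)[C@H](CO[Si](C(C)C)(C(C)C)C(C)C)C1=C
F7 | step 8 | (1R,2S)-3-methylene-2-{[(triisopropylsilyl)oxy]methyl}-1-(3,4,5-trimethoxyphenyl)butane-1,4-diol | OCC(=C)[C@@H](CO[Si](C(C)C)(C(C)C)C(C)C)[C@@H](O)c1cc(OC)c(OC)c(OC)c1
F8 | step 9 | {[(2R,3S)-4-(3,4-dimethoxybenzylidene)-2-(3,4,5-trimethoxyphenyl)tetrahydrofuran-3-yl]methoxy}triisopropylsilane, E/Z mixture | COc1ccc(C=C2CO[C@@H](c3cc(OC)c(OC)c(OC)c3)[C@@H]2CO[Si](C(C)C)(C(C)C)C(C)C)cc1OC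
F9 | step 6 | (S)-4-(3,4,5-trimethoxyphenyl)-3-{[(triisopropylsilyl)oxy]methyl}butanoic acid | OC(=O)C[C@@H](CO[Si](C(C)C)(C(C)C)C(C)C)Cc1cc(OC)c(OC)c(OC)c1
F10 | step 6 | methyl (S)-4-(3,4,5-trimethoxyphenyl)-3-{[(triisopropylsilyl)oxy]methyl}butanoate | COC(=O)C[C@@H](CO[Si](C(C)C)(C(C)C)C(C)C)Cc1cc(OC)c(OC)c(OC)c1
F11 | step 6 | methyl (3S)-2-[(dimethylamino)methyl]-4-(3,4,5-trimethoxyphenyl)-3-{[(triisopropylsilyl)oxy]methyl}butanoate, epimers at C2 | COC(=O)C(CN(C)C)[C@@H](CO[Si](C(C)C)(C(C)C)C(C)C)Cc1cc(OC)c(OC)c(OC)c1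
F12 | step 6 | {(3S)-2-(methoxycarbonyl)-4-(3,4,5-trimethoxyphenyl)-3-{[(triisopropylsilyl)oxy]methyl}butyl}trimethylammonium iodide, epimers at C2 | COC(=O)C(C[N+](C)(C)C)[C@@H](CO[Si](C(C)C)(C(C)C)C(C)C)Cc1cc(OC)c(OC)c(OC)c1.[I-]
F13 | step 6 | methyl (S)-2-methylene-4-(3,4,5-trimethoxyphenyl)-3-{[(triisopropylsilyl)oxy]methyl}butanoate | COC(=O)C(=C)[C@@H](CO[Si](C(C)C)(C(C)C)C(C)C)Cc1cc(OC)c(OC)c(OC)c1
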